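**Remark on the chemistry.** Atoms are numbered as in the carbocycle throughout: C1 is the quaternary carbinol carbon, C7 its exocyclic CH2O carbon, C2 and C3 carry the acetates, C4=C5 is the alkene, C6 is the secondary carbinol. Carbocycles are named with these locants. Glycosides 2 and 3 and lactols 4 and 14 are carried as anomeric mixtures (anomeric carbon written without configuration); that carbon later becomes an aldehyde or carbonyl carbon, so this has no consequence.

## Analysis of the target

Target 24 is a cyclohex-4-ene whose four sp3 ring carbons all carry oxygen and whose quaternary carbon C1 also carries the benzoyloxymethyl carbon C7. The stereocentres C6, C1, C2 and C3 are contiguous, (1S,2R,3S,6S): the tertiary hydroxyl on C1 is cis to the C2 acetate and to the C6 hydroxyl, and the C3 acetate is trans to the C2 acetate. The five oxygens are in three states (two secondary acetates, one primary benzoate, a free tertiary and a free allylic secondary hydroxyl), so the order of unmasking matters as much as the skeleton. The esters sit 1,2 and 1,3 to free hydroxyls, so base invites acyl migration; C3–O and C6–O are both allylic and can ionise; and the ring is only eliminations away from an arene. The hard part is the fully substituted C1, flanked by two oxygenated stereocentres, in a ring with no carbonyl handle. The feature used is the C1–C6 bond beside the C4=C5 alkene: with C7 at the carboxyl level, C7(=O)–C1–C6–C5=C4 is a γ,δ-unsaturated acid, the imprint of a [3,3] shift in which C4 was bound to the carboxyl oxygen. Because C4 and C1 are already linked through C2 and C3, that ester is a δ-lactone (ring atoms C7, C1, C2, C3, C4, O), and its five carbons with the trans oxygens on C2 and C3 map onto D-xylose 1.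

## Retrosynthetic reasoning

**Acyl pattern (24 back to 21).** The C6 hydroxyl is released last, from 4-methoxybenzyl ether 23, by a neutral oxidative cleavage, so that the free allylic hydroxyl never meets base or strong acid next to three esters. The two acetates of 23 come from triol 22. The tertiary C1 hydroxyl needs no protection there, since it is too hindered to be acetylated under conditions that esterify C2–OH and C3–OH. Triol 22 comes from tris(methoxymethyl) ether 21. Putting the same ether on O1, O2 and O3 is allowed because the only distinction needed among them is made by reactivity at the acetylation.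

**C7 oxidation level (21 back to 19).** The benzoate of 21 is put on primary alcohol 20 while it is the only free hydroxyl, and 20 is the reduction product of acid 19. Raising C7 to the acid exposes the γ,δ-unsaturated acid.

**Key disconnection (19 back to 15).** The C1–C6 bond is cut and the C4–O bond restored, giving lactone 15 via its silyl ketene acetal 17. This one cut removes the ring, the quaternary centre and the C6 stereocentre together; cutting C2–C3, C3–C4 or C5–C6 instead would leave C1 to be built separately. The forward reaction must enolise a lactone with a β-alkoxy group without elimination, bond C1 on the correct face, and place C6–O cis to C1–O. The face is dictated by C4 and the C6 sense by the Z geometry of the enol ether.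

**Lactone and alkene geometry (15 back to 11).** The C7–O(C4) ester bond of 15 comes from diol 12 by oxidation of its primary alcohol and closure through lactol 14. The Z enol ether of 12 comes from alkynyl ether 11 by semi-hydrogenation, so the geometry needs no separate control.

**C4–C5 bond (11 back to 4 and 7).** Lithium alkoxyacetylide 9, made from dichlorovinyl ether 7, adds to the aldehyde carbon of lactol 4 through its open form 10. This brings in C5, C6 and O6, already carrying the group that protects O6 to the end. The demand is anti addition relative to C3–O (Felkin–Anh). Ether 7 comes from alcohol 5 and trichloroethylene 6.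

**Sugar part (4 back to 1).** D-Xylose 1 supplies C4, C3, C2, C1 and C7 (its C1 to C5) with the correct C3 and C2 configurations. Its remaining stereocentre (route C1) is erased in ketene acetal 17, so both lactone epimers are usable. The pyranoside 2 keeps the aldehyde and the future C7 oxygen tied in one ring, so the three other hydroxyls are protected alike in one step (3) before the anomeric benzyl group is removed to give 4.

## Alternatives that were turned down

**Alternative 1:** No ring C–C bond is cut; the carbocycle is an oxidised arene, the achiral cross-conjugated dienone A1. The key step would be an enantioselective nucleophilic epoxidation of one of its two enantiotopic enone double bonds, on the face of the tertiary hydroxyl, giving epoxy enone A2. A Wharton transposition would then give the C4=C5 alkene and the C6 hydroxyl cis to C1–OH.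
- For: the ring comes free, induction is catalytic, and the route is shorter than the chosen one. On step economy this alternative is the stronger.
- Against: the absolute configuration of every centre rests on a catalyst choosing between two nearly identical alkenes. The transposition gives a cyclohexa-2,4-dienol with hydroxyls on C1 and C6, one dehydration from an arene. The remaining C2=C3 bond, now part of a diene, must still be turned into a trans-diol with C2–O cis to C1–O, which raises regiochemical (1,2 against 1,4) and facial problems.
- Comparison: the chosen route is longer but takes C2 and C3 from D-xylose with certainty, creates C1 and C6 by intramolecular chirality transfer, and has no aromatisable diene on its path.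

**Alternative 2:** The C3–C4 ring bond is cut. The acyclic aldehyde A3, carrying a (Z)-alkenyl iodide, would be closed with CrCl2 and catalytic NiCl2 (Nozaki–Hiyama–Kishi) to cyclohexenol A4.
- For: the reaction tolerates esters and the acetonide and closes six-membered rings well. A4 already carries the benzoate and one acetate, so only acetylation and acetonide hydrolysis remain. The end-game is shorter than the five steps that follow the chosen key step, and here this alternative is stronger.
- Against: A3 must already contain the quaternary C1 with correct configuration relative to C2 and C6, so the hardest centre is left to earlier acyclic chemistry on a branched sugar chain. A3 is an α-acetoxy aldehyde with a β-oxygen, prone to epimerisation and elimination. The new C3 configuration depends on an uncertain facial preference, and the metal is stoichiometric.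
- Comparison: the chosen key step makes the quaternary centre and the ring in the same event, with both new centres fixed by geometry.

**Alternative 3:** The exocyclic C1–C7 bond is cut. A sulfoxonium methylide would add to the C1 ketone of the protected inosose A5 to give spiro-oxirane A6 (C7 equatorial, oxygen axial), later opened at C7 by benzoate.
- For: the ring and the C2, C3 and C6 oxygens pre-exist, and reversible betaine formation gives the equatorial C–C bond reliably. In predictability of C1 and in having no ring-forming risk this alternative is stronger than the chosen one.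
- Against: the cyclitol source is meso, so a resolution or desymmetrisation is needed. Six hydroxyls must be sorted into five roles (A6 carries three kinds of protecting group). Two oxygens, on C4 and C5, are installed only to be excised by a late vicinal deoxygenation. The step count would be about twice that of the chosen route.
- Comparison: the chosen route carries only the atoms the target keeps, at the price of one demanding pericyclic step.

Key step: step 8

## Route

**Step 1**
Reactants: 1 D-xylose
Product: 2 benzyl D-xylopyranoside (α/β mixture)
Conditions: BnOH (solvent), anhydrous HCl (cat.), 60 °C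
Reagents that add atoms: benzyl alcohol, OCc1ccccc1
Why: Fischer glycosidation under thermodynamic control favours the pyranosides, which tie the aldehyde carbon and O5 into one ring and leave O2, O3 and O4 free; both anomers are usable because the anomeric centre is cleared in step 3.

**Step 2**
Reactants: 2 benzyl D-xylopyranoside
Product: 3 benzyl 2,3,4-tri-O-(methoxymethyl)-D-xylopyranoside (α/β mixture)
Conditions: MeOCH2Cl, i-Pr2NEt, n-Bu4NI (cat.), CH2Cl2, 0 °C → reflux
Reagents that add atoms: chloromethyl methyl ether, COCCl
Why: Alkylation of the three secondary hydroxyls by the α-chloro ether (via its oxocarbenium ion) under amine base is standard acetal protection; no stereocentre is touched, and the small acyclic ethers are chosen because a cyclic diol protecting group could not span the trans C2/C3 oxygens in the later boat transition state.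

**Step 3**
Reactants: 3 benzyl 2,3,4-tri-O-(methoxymethyl)-D-xylopyranoside
Product: 4 2,3,4-tri-O-(methoxymethyl)-D-xylopyranose (lactol, α/β mixture)
Conditions: H2 (1 atm), Pd/C, EtOAc/EtOH, rt
Reagents that add atoms: none
Why: Hydrogenolysis cleaves the benzylic C–O bond of the glycoside and leaves the methoxymethyl acetals, releasing the lactol as a masked aldehyde whose O5 stays protected by the ring.

**Step 4**
Reactants: 5 4-methoxybenzyl alcohol; 6 trichloroethylene
Product: 7 (E)-1,2-dichlorovinyl 4-methoxybenzyl ether
Conditions: KH, THF, 0 °C; then 6, −50 °C → rt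
Reagents that add atoms: none
Why: The potassium alkoxide adds to dichloroacetylene formed in situ from 6 by dehydrochlorination; anti addition gives the E dichlorovinyl ether, the standard precursor of alkoxyacetylides.

**Step 5**
Reactants: 4 2,3,4-tri-O-(methoxymethyl)-D-xylopyranose; 7 (E)-1,2-dichlorovinyl 4-methoxybenzyl ether
Product: 11 2-deoxy-1-O-(4-methoxybenzyl)-4,5,6-tri-O-(methoxymethyl)-D-gulo-hept-1-ynitol (route C4 carbinol S), via chloroalkynyl ether 8 (not isolated), via lithium alkoxyacetylide 9 (not isolated), via open-chain aldehyde 10 (not isolated)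
Conditions: 7 (excess), n-BuLi (2 equiv per 7), THF, −78 → −40 °C; then DMPU, 4, −78 → −20 °C; aq. NH4Cl
Reagents that add atoms: none
Why: n-BuLi eliminates HCl from 7 to give 8 and then exchanges chlorine for lithium to give 9; one equivalent of 9 deprotonates the lactol, and its open form 10 is attacked at the aldehyde carbon (acetylide addition to a sugar lactol). The new C4 centre is set by polar Felkin–Anh control: with lithium in THF/DMPU no chelate forms, the C3 alkoxy group lies anti to the incoming acetylide, and the 3,4-anti (D-gulo) alcohol should predominate; any C4 epimer is removed by chromatography here or at lactone 15.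

**Step 6**
Reactants: 11 2-deoxy-1-O-(4-methoxybenzyl)-4,5,6-tri-O-(methoxymethyl)-D-gulo-hept-1-ynitol
Product: 12 (Z)-2-deoxy-1-O-(4-methoxybenzyl)-4,5,6-tri-O-(methoxymethyl)-D-gulo-hept-1-enitol
Conditions: H2 (1 atm), Pd/CaCO3 poisoned with Pb(OAc)2, quinoline, EtOAc/Et3N, rt
Reagents that add atoms: none
Why: Lindlar semi-hydrogenation adds hydrogen syn to the alkynyl ether and stops at the Z enol ether; the amine-buffered medium keeps the acid-labile γ-hydroxy enol ether intact and the benzylic ether is not cleaved on the poisoned catalyst.

**Step 7**
Reactants: 12 (Z)-2-deoxy-1-O-(4-methoxybenzyl)-4,5,6-tri-O-(methoxymethyl)-D-gulo-hept-1-enitol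
Product: 15 (3S,4R,5S,6S)-6-[(Z)-2-(4-methoxybenzyloxy)ethenyl]-3,4,5-tris(methoxymethoxy)oxan-2-one (ring carbons 2 to 6 are route C7 and C1 to C4), via hydroxy aldehyde 13 (not isolated), via lactol 14 (not isolated)
Conditions: [Cu(MeCN)4]OTf (cat.), 2,2'-bipyridyl (cat.), TEMPO (cat.), N-methylimidazole (cat.), MeCN, air, rt
Reagents that add atoms: none
Why: Copper/nitroxyl aerobic oxidation takes the unhindered primary alcohol in preference to the secondary allylic one; aldehyde 13 closes to six-membered lactol 14, which is oxidised again to the lactone (oxidative lactonisation of a 1,5-diol). No acid and no oxoammonium salt is generated, which suits the enol ether, and any epimerisation at C1 is harmless because C1 becomes planar in step 8.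

**Step 8**
Reactants: 15 (3S,4R,5S,6S)-6-[(Z)-2-(4-methoxybenzyloxy)ethenyl]-3,4,5-tris(methoxymethoxy)oxan-2-one
Product: 19 (1S,2R,3S,6S)-6-(4-methoxybenzyloxy)-1,2,3-tris(methoxymethoxy)cyclohex-4-ene-1-carboxylic acid, via lithium enolate 16 (not isolated), via silyl ketene acetal 17 (not isolated), via trimethylsilyl ester 18 (not isolated)
Conditions: Me3SiCl/Et3N (premixed), THF, −100 °C; LiN(i-Pr)2; → rt; PhMe, 100 °C; then H2O/THF, pH 4
Reagents that add atoms: none
Why: This is an Ireland–Claisen rearrangement of a lactone ketene acetal, a ring-contracting [3,3] shift. Base is added to 15 in the presence of the silyl chloride at −100 °C, so enolate 16 is silylated to 17 as it forms and has no time to expel the C2 methoxymethoxy group, which in the all-equatorial lactone is also poorly aligned with the enolate π system. On warming, C1 bonds to C6 while the C4–O bond breaks, concertedly and suprafacially on both three-atom units; the alkoxy group on C6 weakens the C4–O bond and lowers the barrier, as in the rearrangement of glycal esters. The closest known reaction type is the ring contraction of six-membered lactone silyl ketene acetals bearing a 6-alkenyl group to cyclohexene or dihydropyran carboxylic acids. The carbocycle closes by joining the two termini of a 1,5-diene that is already tied through C2–C3, which allows only a boat-like, bicyclo[2.2.2]octane-type transition state. At C1 the alkenyl group, held on one face of the lactone by the S centre C4, can reach only that face of the planar ketene acetal, which places C1–O cis to C2–O; both C1 epimers of 15 give the same 17. At C6 the Z geometry puts the 4-methoxybenzyloxy group on the inner side beside C2–O in the boat, so C6–O ends cis to C1–O. The selectivities needed are therefore the bonding face at C1 and the sense at C6, secured by the C4 configuration from step 5 and the alkene geometry from step 6; aqueous work-up cleaves silyl ester 18 to acid 19.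

**Step 9**
Reactants: 19 (1S,2R,3S,6S)-6-(4-methoxybenzyloxy)-1,2,3-tris(methoxymethoxy)cyclohex-4-ene-1-carboxylic acid
Product: 20 [(1S,2R,3S,6S)-6-(4-methoxybenzyloxy)-1,2,3-tris(methoxymethoxy)cyclohex-4-en-1-yl]methanol
Conditions: LiAlH4, THF, 0 → 50 °C
Reagents that add atoms: none
Why: Hydride reduction of the carboxylic acid (through its carboxylate) gives the neopentyl-type primary alcohol; ethers, acetals and the isolated alkene are inert to the reagent.

**Step 10**
Reactants: 20 [(1S,2R,3S,6S)-6-(4-methoxybenzyloxy)-1,2,3-tris(methoxymethoxy)cyclohex-4-en-1-yl]methanol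
Product: 21 [(1S,2R,3S,6S)-6-(4-methoxybenzyloxy)-1,2,3-tris(methoxymethoxy)cyclohex-4-en-1-yl]methyl benzoate
Conditions: BzCl, pyridine, DMAP (cat.), CH2Cl2, 0 °C → rt
Reagents that add atoms: benzoyl chloride, O=C(Cl)c1ccccc1
Why: DMAP-catalysed acylation of the only free hydroxyl puts the benzoate on C7 before any other oxygen is unmasked, so no regiochemical question arises.

**Step 11**
Reactants: 21 [(1S,2R,3S,6S)-6-(4-methoxybenzyloxy)-1,2,3-tris(methoxymethoxy)cyclohex-4-en-1-yl]methyl benzoate
Product: 22 [(1R,2R,3S,6S)-1,2,3-trihydroxy-6-(4-methoxybenzyloxy)cyclohex-4-en-1-yl]methyl benzoate (same spatial arrangement; the C1 descriptor changes with priorities only)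
Conditions: Me3SiOTf, 2,2'-bipyridyl, CH2Cl2, 0 °C → rt; then H2O
Reagents that add atoms: none
Why: The silyl triflate activates the terminal methoxy oxygen of each methoxymethyl acetal and bipyridyl captures the resulting cation at its unhindered CH2, so no free protic acid appears; water then releases the alcohols (non-acidic acetal cleavage). The 4-methoxybenzyl ether, the benzoate and the two allylic C–O bonds should be left alone.

**Step 12**
Reactants: 22 [(1R,2R,3S,6S)-1,2,3-trihydroxy-6-(4-methoxybenzyloxy)cyclohex-4-en-1-yl]methyl benzoate
Product: 23 [(1S,2R,3S,6S)-2,3-diacetoxy-1-hydroxy-6-(4-methoxybenzyloxy)cyclohex-4-en-1-yl]methyl benzoate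
Conditions: Ac2O, pyridine, DMAP (cat.), CH2Cl2, 0 °C → rt
Reagents that add atoms: acetic anhydride, CC(=O)OC(C)=O
Why: Acetylation takes the two secondary hydroxyls; the tertiary C1 hydroxyl, flanked by three substituted carbons, does not react under these unforced conditions, which is why it needed no protecting group of its own.

**Step 13**
Reactants: 23 [(1S,2R,3S,6S)-2,3-diacetoxy-1-hydroxy-6-(4-methoxybenzyloxy)cyclohex-4-en-1-yl]methyl benzoate
Product: 24 [(1S,2R,3S,6S)-2,3-diacetoxy-1,6-dihydroxycyclohex-4-en-1-yl]methyl benzoate (target)
Conditions: DDQ, CH2Cl2/pH 7 phosphate buffer, 0 °C → rt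
Reagents that add atoms: none
Why: Oxidative cleavage of the 4-methoxybenzyl ether (hydride abstraction to an oxocarbenium ion that water hydrolyses) frees the C6 hydroxyl under neutral conditions, so the esters neither migrate nor hydrolyse and no stereocentre is touched.

## Compound list

1 | D-xylose | O=C[C@H](O)[C@@H](O)[C@H](O)CO | starting material
2 | benzyl D-xylopyranoside (α/β mixture) | c1ccccc1COC2[C@H](O)[C@@H](O)[C@H](O)CO2 | intermediate
3 | benzyl 2,3,4-tri-O-(methoxymethyl)-D-xylopyranoside (α/β mixture) | c1ccccc1COC2[C@H](OCOC)[C@@H](OCOC)[C@H](OCOC)CO2 | intermediate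
4 | 2,3,4-tri-O-(methoxymethyl)-D-xylopyranose (lactol, α/β mixture) | OC1[C@H](OCOC)[C@@H](OCOC)[C@H](OCOC)CO1 | intermediate
5 | 4-methoxybenzyl alcohol | COc1ccc(CO)cc1 | starting material
6 | trichloroethylene | ClC=C(Cl)Cl | starting material
7 | (E)-1,2-dichlorovinyl 4-methoxybenzyl ether | COc1ccc(CO/C(Cl)=C\Cl)cc1 | intermediate
8 | chloroethynyl 4-methoxybenzyl ether (not isolated) | COc1ccc(COC#CCl)cc1 | intermediate
9 | lithium 2-(4-methoxybenzyloxy)ethynide (not isolated) | [Li]C#COCc1ccc(OC)cc1 | intermediate
10 | 2,3,4-tri-O-(methoxymethyl)-aldehydo-D-xylose, open form of 4, present as its lithium alkoxide (not isolated) | O=C[C@H](OCOC)[C@@H](OCOC)[C@H](OCOC)CO | intermediate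
11 | 2-deoxy-1-O-(4-methoxybenzyl)-4,5,6-tri-O-(methoxymethyl)-D-gulo-hept-1-ynitol (route C4 carbinol S, anti to C3–O) | OC[C@@H](OCOC)[C@H](OCOC)[C@@H](OCOC)[C@@H](O)C#COCc1ccc(OC)cc1 | intermediate
12 | (Z)-2-deoxy-1-O-(4-methoxybenzyl)-4,5,6-tri-O-(methoxymethyl)-D-gulo-hept-1-enitol | OC[C@@H](OCOC)[C@H](OCOC)[C@@H](OCOC)[C@@H](O)/C=C\OCc1ccc(OC)cc1 | intermediate
13 | (Z)-6-deoxy-7-O-(4-methoxybenzyl)-2,3,4-tri-O-(methoxymethyl)-aldehydo-L-gluco-hept-6-enose (chain of 12 numbered from C7; not isolated) | O=C[C@@H](OCOC)[C@H](OCOC)[C@@H](OCOC)[C@@H](O)/C=C\OCc1ccc(OC)cc1 | intermediate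
14 | (Z)-6-deoxy-7-O-(4-methoxybenzyl)-2,3,4-tri-O-(methoxymethyl)-L-gluco-hept-6-enopyranose (lactol, anomeric mixture; not isolated) | OC1[C@@H](OCOC)[C@H](OCOC)[C@@H](OCOC)[C@H](/C=C\OCc2ccc(OC)cc2)O1 | intermediate
15 | (3S,4R,5S,6S)-6-[(Z)-2-(4-methoxybenzyloxy)ethenyl]-3,4,5-tris(methoxymethoxy)oxan-2-one (all ring substituents trans) | O=C1[C@@H](OCOC)[C@H](OCOC)[C@@H](OCOC)[C@H](/C=C\OCc2ccc(OC)cc2)O1 | intermediate
16 | lithium enolate of 15 (not isolated) | [Li]OC1=C(OCOC)[C@H](OCOC)[C@@H](OCOC)[C@H](/C=C\OCc2ccc(OC)cc2)O1 | intermediate
17 | trimethylsilyl ketene acetal of 15 (not isolated) | C[Si](C)(C)OC1=C(OCOC)[C@H](OCOC)[C@@H](OCOC)[C@H](/C=C\OCc2ccc(OC)cc2)O1 | intermediate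
18 | trimethylsilyl ester of 19 (not isolated) | COCO[C@H]1C=C[C@H](OCc2ccc(OC)cc2)[C@@](OCOC)(C(=O)O[Si](C)(C)C)[C@@H]1OCOC | intermediate
19 | (1S,2R,3S,6S)-6-(4-methoxybenzyloxy)-1,2,3-tris(methoxymethoxy)cyclohex-4-ene-1-carboxylic acid | COCO[C@H]1C=C[C@H](OCc2ccc(OC)cc2)[C@@](OCOC)(C(=O)O)[C@@H]1OCOC | intermediate
20 | [(1S,2R,3S,6S)-6-(4-methoxybenzyloxy)-1,2,3-tris(methoxymethoxy)cyclohex-4-en-1-yl]methanol | COCO[C@H]1C=C[C@H](OCc2ccc(OC)cc2)[C@@](OCOC)(CO)[C@@H]1OCOC | intermediate
21 | [(1S,2R,3S,6S)-6-(4-methoxybenzyloxy)-1,2,3-tris(methoxymethoxy)cyclohex-4-en-1-yl]methyl benzoate | COCO[C@H]1C=C[C@H](OCc2ccc(OC)cc2)[C@@](OCOC)(COC(=O)c2ccccc2)[C@@H]1OCOC | intermediate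
22 | [(1R,2R,3S,6S)-1,2,3-trihydroxy-6-(4-methoxybenzyloxy)cyclohex-4-en-1-yl]methyl benzoate | O[C@H]1C=C[C@H](OCc2ccc(OC)cc2)[C@@](O)(COC(=O)c2ccccc2)[C@@H]1O | intermediate
23 | [(1S,2R,3S,6S)-2,3-diacetoxy-1-hydroxy-6-(4-methoxybenzyloxy)cyclohex-4-en-1-yl]methyl benzoate | CC(=O)O[C@H]1C=C[C@H](OCc2ccc(OC)cc2)[C@@](O)(COC(=O)c2ccccc2)[C@@H]1OC(C)=O | intermediate
24 | [(1S,2R,3S,6S)-2,3-diacetoxy-1,6-dihydroxycyclohex-4-en-1-yl]methyl benzoate | CC(=O)O[C@H]1C=C[C@H](O)[C@@](O)(COC(=O)c2ccccc2)[C@@H]1OC(C)=O | target

## Step count and least certain steps

Total step count: 13. Longest linear sequence: 12 steps (steps 1 to 3 and 5 to 13, from D-xylose); step 4 is a one-step side branch.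

**Step 8 (key step).** The enolate may lose the C2 methoxymethoxy group by β-elimination before it is silylated. The boat rearrangement may also be slow, because the inward-pointing 4-methoxybenzyloxy group is pressed against C2–O, so that the ketene acetal decays by C-silylation or hydrolysis instead. Fallback, setting out from 15 and coming back at 20: the same [3,3] disconnection is run one oxidation level lower, with no enolate. Lactone 15 is reduced with i-Bu2AlH at −78 °C to lactol 14. Lactol 14 is dehydrated (methanesulfonic anhydride and Et3N, then DBU) to the 2-alkoxy glycal F1, a cyclic allyl vinyl ether with a C7=C1 double bond. F1 is heated in o-dichlorobenzene at about 180 °C with a trace of hindered amine; the Claisen ring contraction passes through the same boat with the same stereochemical course and gives the cyclohexene carbaldehyde F2. NaBH4 then reduces F2 to alcohol 20.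

**Step 5.** Facial selectivity at the aldehyde carbon may be poor if a lithium chelate between the carbonyl and a neighbouring oxygen competes with the Felkin–Anh mode. The C4 epimer would lead to the wrong face at C1 in step 8. Enolisation of 10 with epimerisation at C3 is a lesser risk. Fallback, setting out from 4 and coming back at 11: the stereocentre is made by reduction instead of addition. Lactol 4 is oxidised with Dess–Martin periodinane to the xylonolactone F3. Acetylide 9 adds to F3 to give the alkynyl hemiketal F4, in equilibrium with its open keto form. Zn(BH4)2 in Et2O reduces the ketone under chelation control (zinc held between the ketone and the C3 methoxymethoxy oxygen, hydride from the side of C3–H), which gives the anti diol 11.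

**Step 7.** The electron-rich γ-hydroxy enol ether may be degraded, the allylic C4 carbinol may be oxidised before the lactol closes, or the reaction may stall at lactol 14. Fallback, setting out from 11 and coming back at 15: the order of steps 6 and 7 is reversed, so that no enol ether is present during the oxidation. Alkyne diol 11 is oxidised under the same copper/nitroxyl conditions to the alkynyl lactone F5. F5 is then semi-hydrogenated (H2, Pd/CaCO3 poisoned with Pb(OAc)2, quinoline) to 15.

**Step 11.** The 4-methoxybenzyl ether may be lost together with the acetals, the hindered tertiary acetal may cleave incompletely, or the benzoyl group may migrate once neighbouring hydroxyls are free. Fallback, setting out from 21 and coming back at 24: the protecting group on O6 is exchanged before the acetals are removed.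
- DDQ in buffered CH2Cl2 removes the 4-methoxybenzyl group of 21 (no free neighbouring hydroxyl at this stage) to give the C6 alcohol F6.
- i-Pr3SiOTf and 2,6-lutidine give the triisopropylsilyl ether F7.
- HCl in MeOH, now free to be as strong as needed, gives the triol F8.
- Ac2O and pyridine give the diacetate F9.
- HF·pyridine removes the silyl group under non-basic conditions to give 24.

**Step 13.** The oxocarbenium ion formed from the benzylic ether may be captured by the cis C1 hydroxyl, giving a cyclic acetal instead of being hydrolysed; over-oxidation of the freed allylic alcohol is a lesser risk. Fallback, setting out from 23 and coming back at 24: the capture is made deliberate. DDQ with 4 Å molecular sieves in dry CH2Cl2 converts 23 wholly into the 4-methoxybenzylidene acetal F10 spanning O1 and O6. F10 is hydrolysed with 80% aqueous AcOH at rt to 24, conditions under which the esters do not migrate.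

## Further compounds

F1 | step 8 | (2S,3S,4R)-2-[(Z)-2-(4-methoxybenzyloxy)ethenyl]-3,4,5-tris(methoxymethoxy)-3,4-dihydro-2H-pyran (2-alkoxy glycal from 14) | COCOC1=CO[C@@H](/C=C\OCc2ccc(OC)cc2)[C@H](OCOC)[C@H]1OCOC
F2 | step 8 | (1S,2R,3S,6S)-6-(4-methoxybenzyloxy)-1,2,3-tris(methoxymethoxy)cyclohex-4-ene-1-carbaldehyde | COCO[C@H]1C=C[C@H](OCc2ccc(OC)cc2)[C@@](OCOC)(C=O)[C@@H]1OCOC
F3 | step 5 | 2,3,4-tri-O-(methoxymethyl)-D-xylono-1,5-lactone | O=C1[C@H](OCOC)[C@@H](OCOC)[C@H](OCOC)CO1
F4 | step 5 | 1-C-[(4-methoxybenzyloxy)ethynyl]-2,3,4-tri-O-(methoxymethyl)-D-xylopyranose (hemiketal, anomeric mixture) | OC1(C#COCc2ccc(OC)cc2)[C@H](OCOC)[C@@H](OCOC)[C@H](OCOC)CO1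
F5 | step 7 | (3S,4R,5S,6S)-6-[(4-methoxybenzyloxy)ethynyl]-3,4,5-tris(methoxymethoxy)oxan-2-one | O=C1[C@@H](OCOC)[C@H](OCOC)[C@@H](OCOC)[C@H](C#COCc2ccc(OC)cc2)O1
F6 | step 11 | C6 alcohol (21 without its 4-methoxybenzyl group) | COCO[C@H]1C=C[C@H](O)[C@@](OCOC)(COC(=O)c2ccccc2)[C@@H]1OCOC
F7 | step 11 | 6-O-triisopropylsilyl ether of F6 | COCO[C@H]1C=C[C@H](O[Si](C(C)C)(C(C)C)C(C)C)[C@@](OCOC)(COC(=O)c2ccccc2)[C@@H]1OCOC
F8 | step 11 | 1,2,3-triol with 6-O-triisopropylsilyl ether and C7 benzoate | O[C@H]1C=C[C@H](O[Si](C(C)C)(C(C)C)C(C)C)[C@@](O)(COC(=O)c2ccccc2)[C@@H]1O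
F9 | step 11 | 2,3-diacetate of F8 (6-O-triisopropylsilyl ether of 24) | CC(=O)O[C@H]1C=C[C@H](O[Si](C(C)C)(C(C)C)C(C)C)[C@@](O)(COC(=O)c2ccccc2)[C@@H]1OC(C)=O
F10 | step 13 | 1,6-O-(4-methoxybenzylidene) acetal of 24 (acetal carbon as a mixture) | CC(=O)O[C@H]1C=C[C@@H]2OC(c3ccc(OC)cc3)O[C@]2(COC(=O)c3ccccc3)[C@@H]1OC(C)=O
A1 | alternative 1 | 4-hydroxy-4-[(tert-butyldimethylsilyloxy)methyl]cyclohexa-2,5-dien-1-one | O=C1C=CC(O)(CO[Si](C)(C)C(C)(C)C)C=C1
A2 | alternative 1 | mono-epoxide of A1 with the oxirane syn to the tertiary hydroxyl (oxirane on C5 and C6 in target numbering) | C1=CC(=O)[C@@H]2O[C@@H]2[C@@]1(O)CO[Si](C)(C)C(C)(C)C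
A3 | alternative 2 | acyclic C3 aldehyde with C2 acetate, C1/C6 acetonide, C7 benzoate and (Z)-alkenyl iodide at C4 | O=C[C@@H](OC(C)=O)[C@@]1(COC(=O)c2ccccc2)OC(C)(C)O[C@H]1/C=C\I
A4 | alternative 2 | cyclohexenol with free C3 hydroxyl, C2 acetate, C1/C6 acetonide and C7 benzoate | O[C@H]1C=C[C@@H]2OC(C)(C)O[C@]2(COC(=O)c3ccccc3)[C@@H]1OC(C)=O
A5 | alternative 3 | protected inosose (C1 ketone; two benzyl, two 4-methoxybenzyl and one tert-butyldiphenylsilyl ether) | COc1ccc(CO[C@H]2[C@H](OCc3ccccc3)[C@@H](OCc3ccccc3)[C@H](O[Si](C(C)(C)C)(c3ccccc3)c3ccccc3)C(=O)[C@@H]2OCc2ccc(OC)cc2)cc1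
A6 | alternative 3 | spiro-oxirane at C1 of A5 with axial oxygen and equatorial C7 | COc1ccc(CO[C@H]2[C@H](OCc3ccccc3)[C@@H](OCc3ccccc3)[C@H](O[Si](C(C)(C)C)(c3ccccc3)c3ccccc3)[C@@]3(CO3)[C@@H]2OCc2ccc(OC)cc2)cc1
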